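**Plan**

- Retrosynthesis: the C5 allyl group goes back to an O6 allyl ether, the C3 methyl to a C3 methyl ester, and the C3–C3a bond is cut so that the ester carbon returns into the ring as C4 of a (2S)-7-benzyloxyflavanone. The flavanone C2–aryl bond is then cut to a chromone and an arylboronic acid.
- Enabling feature: C3 of the target carries ring carbon C3a and a one-carbon branch. This is the pattern left when the ring A carbon of a 2-arylchroman-4-one moves from C4 to C3 and C4 is pushed out of the ring. The 6-oxygen sits para to that migrating carbon and raises its migratory aptitude.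
- Forward order: ring A is bought, the pyranone ring is closed (chromone), the aryl group is added at C2, the six-membered ring is contracted to the dihydrofuran, the ester is taken down to CH3, and the allyl group is moved from O6 to C5.
- Stereochemistry: C2 comes from a ligand-controlled conjugate addition under divalent palladium; C3 is set trans to C2 by the substrate in the ring contraction.

Key step: step 4

Assumption: the (R)-tert-butyl pyridine–oxazoline ligand is taken to deliver the aryl group to the chromone face that gives 2S, by transfer of the facial sense known for β-substituted cyclic enones. If the sense is the opposite, the (S)-ligand is used and nothing else changes.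

**Route**

Step 1
Reactants: 1 2,4-dihydroxyacetophenone; 2 benzyl bromide
Product: 3 1-[4-(benzyloxy)-2-hydroxyphenyl]ethanone
Conditions: K2CO3 (1.1 equiv), 2 (1.05 equiv), acetone, reflux
Reagents that add atoms: none
Why: Williamson ether synthesis; the 2-hydroxyl is held in a hydrogen bond to the acetyl oxygen, so K2CO3 ionises and benzylates only the 4-hydroxyl.

Step 2
Reactants: 3 1-[4-(benzyloxy)-2-hydroxyphenyl]ethanone
Product: 5 7-(benzyloxy)-4H-chromen-4-one, via enaminone 4 (not isolated)
Conditions: Me2NCH(OMe)2, toluene, 100 °C; evaporate; then conc. HCl, CH2Cl2, 40 °C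
Reagents that add atoms: N,N-dimethylformamide dimethyl acetal, COC(OC)N(C)C
Why: Condensation of the acetyl CH3 with the amide acetal gives the enaminone, and acid then drives conjugate addition of the phenol with loss of dimethylamine (addition–elimination), the standard enaminone route to 3-unsubstituted chromones.

Step 3
Reactants: 5 7-(benzyloxy)-4H-chromen-4-one; 6 3,4,5-trimethoxyphenylboronic acid
Product: 7 (2S)-7-(benzyloxy)-2-(3,4,5-trimethoxyphenyl)-2,3-dihydro-4H-chromen-4-one
Conditions: Pd(OCOCF3)2 (5 mol %), (R)-4-tert-butyl-2-(pyridin-2-yl)-4,5-dihydro-1,3-oxazole (6 mol %), NH4PF6 (30 mol %), H2O (5 equiv), ClCH2CH2Cl, 60 °C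
Reagents that add atoms: none
Why: Asymmetric conjugate addition of an arylboronic acid to a chromone under a cationic divalent palladium pyridine–oxazoline catalyst: transmetalation, face-selective insertion of C2=C3 into the Pd–aryl bond (the ligand sets C2) and protonolysis of the palladium enolate by water, which outruns β-hydride loss and so should give the flavanone and not the flavone.

Step 4
Reactants: 7 (2S)-7-(benzyloxy)-2-(3,4,5-trimethoxyphenyl)-2,3-dihydro-4H-chromen-4-one
Product: 10 methyl (2S,3S)-6-(benzyloxy)-2-(3,4,5-trimethoxyphenyl)-2,3-dihydro-1-benzofuran-3-carboxylate, via methyl enol ether 8 (not isolated), via iodane ketal 9 (not isolated)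
Conditions: HC(OMe)3, conc. H2SO4, rt; then PhI(OAc)2 (1.2 equiv), rt; aqueous NaHCO3 work-up
Reagents that add atoms: trimethyl orthoformate, COC(OC)OC
Why: Acid and the orthoformate convert the ketone through its dimethyl ketal into the methyl enol ether 8; trivalent iodine attacks C3 of 8 on the face away from the pseudo-equatorial C2 aryl group and methanol caps C4, giving ketal 9 with an equatorial C3–I bond antiperiplanar to the C4–C4a ring bond. Ring A carbon C4a then bridges C3 and C4 in a phenonium-like 1,2-shift, iodobenzene leaves, the C3–C3a bond is formed and the dimethoxycarbenium ion left at C4 loses one methyl group on work-up to become the ester. The closest known reaction type is the oxidative ring contraction of flavanones and other cyclic aryl ketones by trivalent iodine or trivalent thallium in trimethyl orthoformate. The dihydrofuran ring arises by ring contraction: a 3-exo-type ipso bridging of the arene onto C3 (spiro-cyclopropane phenonium) followed by opening of the C4–C4a bond. The new stereocentre C3 is controlled by C2, because displacement at C3 goes with inversion and places the extruded carbon trans to the aryl group, which is also the more stable epimer of this epimerisable ester. The step needs the ring A shift to beat the shift of the C2 aryl group (isoflavone) and dehydrogenation (flavone); this is secured by the sp3 ketal at C4 formed in orthoformate, by the 7-benzyloxy group para to C4a, and by the weak bridging power of the 3,4,5-trimethoxyphenyl ring (twisted 4-methoxy, two inductively withdrawing meta methoxy groups).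

Step 5
Reactants: 10 methyl (2S,3S)-6-(benzyloxy)-2-(3,4,5-trimethoxyphenyl)-2,3-dihydro-1-benzofuran-3-carboxylate
Product: 11 [(2S,3R)-6-(benzyloxy)-2-(3,4,5-trimethoxyphenyl)-2,3-dihydro-1-benzofuran-3-yl]methanol
Conditions: LiAlH4, THF, 0 °C; aqueous NaOH work-up
Reagents that add atoms: none
Why: Hydride reduction of an ester to the primary alcohol with LiAlH4; C3 is not deprotonated at 0 °C and already holds the more stable trans arrangement (the descriptor at C3 changes by priority only).

Step 6
Reactants: 11 [(2S,3R)-6-(benzyloxy)-2-(3,4,5-trimethoxyphenyl)-2,3-dihydro-1-benzofuran-3-yl]methanol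
Product: 12 [(2S,3R)-6-(benzyloxy)-2-(3,4,5-trimethoxyphenyl)-2,3-dihydro-1-benzofuran-3-yl]methyl 4-methylbenzenesulfonate
Conditions: TsCl, Et3N, DMAP (cat.), CH2Cl2, 0 °C to rt
Reagents that add atoms: 4-methylbenzenesulfonyl chloride, Cc1ccc(cc1)S(Cl)(=O)=O
Why: Sulfonylation of a primary alcohol under nucleophilic catalysis by DMAP; no stereocentre is touched.

Step 7
Reactants: 12 [(2S,3R)-6-(benzyloxy)-2-(3,4,5-trimethoxyphenyl)-2,3-dihydro-1-benzofuran-3-yl]methyl 4-methylbenzenesulfonate
Product: 13 (2S,3S)-6-(benzyloxy)-3-methyl-2-(3,4,5-trimethoxyphenyl)-2,3-dihydro-1-benzofuran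
Conditions: LiEt3BH, THF, 0 °C to rt
Reagents that add atoms: none
Why: SN2 displacement of a primary tosylate by the strongly nucleophilic hydride of LiEt3BH, which should turn CH2OTs into CH3 faster than E2 loss of the benzylic C3 proton; C3 is not part of the reacting centre.

Step 8
Reactants: 13 (2S,3S)-6-(benzyloxy)-3-methyl-2-(3,4,5-trimethoxyphenyl)-2,3-dihydro-1-benzofuran
Product: 14 (2S,3S)-3-methyl-2-(3,4,5-trimethoxyphenyl)-2,3-dihydro-1-benzofuran-6-ol
Conditions: H2 (1 atm), 10% Pd/C, EtOAc, rt
Reagents that add atoms: none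
Why: Hydrogenolysis of a benzyl aryl ether over palladium; no alkene is present at this stage, and the hindered secondary cyclic benzylic C2–O1 bond is cleaved far more slowly at 1 atm and room temperature.

Step 9
Reactants: 14 (2S,3S)-3-methyl-2-(3,4,5-trimethoxyphenyl)-2,3-dihydro-1-benzofuran-6-ol; 15 allyl bromide
Product: 16 (2S,3S)-3-methyl-6-(prop-2-en-1-yloxy)-2-(3,4,5-trimethoxyphenyl)-2,3-dihydro-1-benzofuran
Conditions: K2CO3, acetone, reflux
Reagents that add atoms: none
Why: Williamson ether synthesis on the only free phenol.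

Step 10
Reactants: 16 (2S,3S)-3-methyl-6-(prop-2-en-1-yloxy)-2-(3,4,5-trimethoxyphenyl)-2,3-dihydro-1-benzofuran
Product: 18 (2S,3S)-3-methyl-5-(prop-2-en-1-yl)-2-(3,4,5-trimethoxyphenyl)-2,3-dihydro-1-benzofuran-6-ol, via ortho dienone 17 (not isolated)
Conditions: PhNEt2, 200 °C, sealed tube
Reagents that add atoms: none
Why: Aromatic Claisen rearrangement, a [3,3]-sigmatropic shift to the ortho dienone 17 followed by tautomerisation; C5 should be preferred over C7 because the meta alkoxy donor O1 directs the allyl group to the position para to it, the fused five-membered ring disfavours bond fixation towards C7, and C7 is flanked by two oxygens.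

**Compound list**

1 | 2,4-dihydroxyacetophenone | CC(=O)c1ccc(O)cc1O | starting material
2 | benzyl bromide | BrCc1ccccc1 | starting material
3 | 1-[4-(benzyloxy)-2-hydroxyphenyl]ethanone | CC(=O)c1ccc(OCc2ccccc2)cc1O | intermediate
4 | (E)-1-[4-(benzyloxy)-2-hydroxyphenyl]-3-(dimethylamino)prop-2-en-1-one (enaminone, not isolated) | CN(C)/C=C/C(=O)c1ccc(OCc2ccccc2)cc1O | intermediate
5 | 7-(benzyloxy)-4H-chromen-4-one | O=c1ccoc2cc(OCc3ccccc3)ccc12 | intermediate
6 | 3,4,5-trimethoxyphenylboronic acid | COc1cc(B(O)O)cc(OC)c1OC | starting material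
7 | (2S)-7-(benzyloxy)-2-(3,4,5-trimethoxyphenyl)-2,3-dihydro-4H-chromen-4-one | c1ccccc1COc1ccc2c(c1)O[C@H](c1cc(OC)c(OC)c(OC)c1)CC2=O | intermediate
8 | (2S)-7-(benzyloxy)-4-methoxy-2-(3,4,5-trimethoxyphenyl)-2H-chromene (methyl enol ether, not isolated) | c1ccccc1COc1ccc2c(c1)O[C@H](c1cc(OC)c(OC)c(OC)c1)C=C2OC | intermediate
9 | (2R,3R)-3-[acetoxy(phenyl)-λ3-iodanyl]-7-(benzyloxy)-4,4-dimethoxy-2-(3,4,5-trimethoxyphenyl)chromane, iodine trans to the aryl group, C2 unchanged in space (not isolated) | c1ccccc1COc1ccc2c(c1)O[C@H](c1cc(OC)c(OC)c(OC)c1)[C@@H](I(OC(C)=O)c1ccccc1)C2(OC)OC | intermediate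
10 | methyl (2S,3S)-6-(benzyloxy)-2-(3,4,5-trimethoxyphenyl)-2,3-dihydro-1-benzofuran-3-carboxylate (2,3-trans) | c1ccccc1COc1ccc2c(c1)O[C@H](c1cc(OC)c(OC)c(OC)c1)[C@H]2C(=O)OC | intermediate
11 | [(2S,3R)-6-(benzyloxy)-2-(3,4,5-trimethoxyphenyl)-2,3-dihydro-1-benzofuran-3-yl]methanol (2,3-trans) | c1ccccc1COc1ccc2c(c1)O[C@H](c1cc(OC)c(OC)c(OC)c1)[C@H]2CO | intermediate
12 | [(2S,3R)-6-(benzyloxy)-2-(3,4,5-trimethoxyphenyl)-2,3-dihydro-1-benzofuran-3-yl]methyl 4-methylbenzenesulfonate (2,3-trans) | c1ccccc1COc1ccc2c(c1)O[C@H](c1cc(OC)c(OC)c(OC)c1)[C@H]2COS(=O)(=O)c1ccc(C)cc1 | intermediate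
13 | (2S,3S)-6-(benzyloxy)-3-methyl-2-(3,4,5-trimethoxyphenyl)-2,3-dihydro-1-benzofuran | c1ccccc1COc1ccc2c(c1)O[C@H](c1cc(OC)c(OC)c(OC)c1)[C@H]2C | intermediate
14 | (2S,3S)-3-methyl-2-(3,4,5-trimethoxyphenyl)-2,3-dihydro-1-benzofuran-6-ol | Oc1ccc2c(c1)O[C@H](c1cc(OC)c(OC)c(OC)c1)[C@H]2C | intermediate
15 | allyl bromide | C=CCBr | starting material
16 | (2S,3S)-3-methyl-6-(prop-2-en-1-yloxy)-2-(3,4,5-trimethoxyphenyl)-2,3-dihydro-1-benzofuran | C=CCOc1ccc2c(c1)O[C@H](c1cc(OC)c(OC)c(OC)c1)[C@H]2C | intermediate
17 | (2S,3S)-3-methyl-5-(prop-2-en-1-yl)-2-(3,4,5-trimethoxyphenyl)-3,5-dihydro-1-benzofuran-6(2H)-one, both C5 epimers (ortho dienone, not isolated) | C=CCC1C=C2C(=CC1=O)O[C@H](c1cc(OC)c(OC)c(OC)c1)[C@H]2C | intermediate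
18 | (2S,3S)-3-methyl-5-(prop-2-en-1-yl)-2-(3,4,5-trimethoxyphenyl)-2,3-dihydro-1-benzofuran-6-ol (CNP0286233.1) | C=CCc1cc2c(cc1O)O[C@H](c1cc(OC)c(OC)c(OC)c1)[C@H]2C | target

**Step count and risks**

Total step count: 10. Longest linear sequence: 10 steps (1 to 18).

Steps most likely to fail:

1. Step 4 (ring contraction). Three processes could compete: the shift of the C2 aryl group or plain dehydrogenation in place of the ring A shift, oxidative attack of the trivalent iodine reagent on the two alkoxy-rich arenes, and acid-induced opening at C2 that would erode the enantiomeric purity. The fallback sets out from 7 and comes back at 10, and makes the same C4-to-C3 shift of ring A by a photochemical Wolff rearrangement. Ketone 7 would be deprotonated with LiN(SiMe3)2 in THF at −78 °C and acylated with 2,2,2-trifluoroethyl trifluoroacetate to (2S)-7-(benzyloxy)-3-(trifluoroacetyl)-2-(3,4,5-trimethoxyphenyl)chroman-4-one F1. Methanesulfonyl azide, Et3N and water in MeCN would then effect detrifluoroacetylative diazo transfer to the 3-diazo ketone F2. Irradiation in MeOH (Pyrex-filtered mercury lamp, rt) should expel N2 with migration of ring A to the carbene carbon and give the ketene F3, which methanol traps. Protonation of the resulting ester enol from the face away from the aryl group should give mainly the cis ester F4, and catalytic NaOMe in MeOH would equilibrate it to the trans ester 10.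

2. Step 3 (conjugate addition). Insertion into the electron-rich vinylogous ester may be slow, so that protodeboronation of 6 wins, or the facial selectivity may be insufficient. The fallback sets out from 3 and comes back at 7. Claisen–Schmidt condensation of 3 with 3,4,5-trimethoxybenzaldehyde (COc1cc(C=O)cc(OC)c1OC; KOH, EtOH, rt) would give the chalcone F5. NaOAc in refluxing EtOH would close it by oxa-Michael addition to the racemic flavanone F6. Kinetic resolution by asymmetric transfer hydrogenation with RuCl[(R,R)-TsDPEN](p-cymene) and HCO2H/Et3N should reduce the 2R ketone faster, with hydride delivered anti to the aryl group, to the cis flavan-4-ol F7. The unreacted 2S ketone 7 would be separated by chromatography.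

3. Step 10 (Claisen rearrangement). Part of the allyl group may migrate to C7, the position between the two oxygens, which would lower the regioselectivity. The fallback sets out from 14 and comes back at 18. Iodination with N-iodosuccinimide in MeCN at 0 °C should occur at C5, ortho to the hydroxyl and para to O1, and give (2S,3S)-5-iodo-3-methyl-2-(3,4,5-trimethoxyphenyl)-2,3-dihydro-1-benzofuran-6-ol F8. Stille coupling of F8 with allyltributylstannane (C=CC[Sn](CCCC)(CCCC)CCCC) under Pd(PPh3)4, a zerovalent palladium catalyst, in toluene at 100 °C would then give 18 with the allyl group fixed at C5.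

**Further compounds**

F1 | step 4 | (2S)-7-(benzyloxy)-3-(trifluoroacetyl)-2-(3,4,5-trimethoxyphenyl)chroman-4-one, C3 epimers, also present as enol | c1ccccc1COc1ccc2c(c1)O[C@H](c1cc(OC)c(OC)c(OC)c1)C(C(=O)C(F)(F)F)C2=O
F2 | step 4 | (2R)-7-(benzyloxy)-3-diazo-2-(3,4,5-trimethoxyphenyl)chroman-4-one, C2 unchanged in space, descriptor changed by priority only | c1ccccc1COc1ccc2c(c1)O[C@H](c1cc(OC)c(OC)c(OC)c1)C(=[N+]=[N-])C2=O
F3 | step 4 | (2R)-6-(benzyloxy)-3-(oxomethylidene)-2-(3,4,5-trimethoxyphenyl)-2,3-dihydro-1-benzofuran (ketene), C2 unchanged in space | c1ccccc1COc1ccc2c(c1)O[C@H](c1cc(OC)c(OC)c(OC)c1)C2=C=O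
F4 | step 4 | methyl (2S,3R)-6-(benzyloxy)-2-(3,4,5-trimethoxyphenyl)-2,3-dihydro-1-benzofuran-3-carboxylate (2,3-cis) | c1ccccc1COc1ccc2c(c1)O[C@H](c1cc(OC)c(OC)c(OC)c1)[C@@H]2C(=O)OC
F5 | step 3 | (E)-1-[4-(benzyloxy)-2-hydroxyphenyl]-3-(3,4,5-trimethoxyphenyl)prop-2-en-1-one | O=C(/C=C/c1cc(OC)c(OC)c(OC)c1)c1ccc(OCc2ccccc2)cc1O
F6 | step 3 | racemic 7-(benzyloxy)-2-(3,4,5-trimethoxyphenyl)-2,3-dihydro-4H-chromen-4-one | c1ccccc1COc1ccc2c(c1)OC(c1cc(OC)c(OC)c(OC)c1)CC2=O
F7 | step 3 | (2R,4R)-7-(benzyloxy)-2-(3,4,5-trimethoxyphenyl)chroman-4-ol (2,4-cis) | c1ccccc1COc1ccc2c(c1)O[C@@H](c1cc(OC)c(OC)c(OC)c1)C[C@H]2O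
F8 | step 10 | (2S,3S)-5-iodo-3-methyl-2-(3,4,5-trimethoxyphenyl)-2,3-dihydro-1-benzofuran-6-ol | Ic1cc2c(cc1O)O[C@H](c1cc(OC)c(OC)c(OC)c1)[C@H]2C
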